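(The constants are invented; the rest is arithmetic.)

Don't take the brisk capture of substrate for a brisk cycle, and don't count the whole charge as working catalyst. You asked for a quick number on this flask, so follow one catalyst molecule and ask for its chances at each fork.

substrate 0.50 mM; free catalyst 3 mol%; impurity 4.2 µM; time 1.5 min

* the state of affairs at 1.5 min: stopped, and by what, or still going (it is still moving / no working catalyst is left / forward and back rates have come level / all of the substrate has reacted)
* conversion of substrate at 1.5 min
* amount of target at 1.5 min, in percent of the substrate charged

- percentages count the substrate that a species holds: one resting dimer counts as two
- two of one species on the left: rate k times its square, two consumed each time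
- the reaction counts as stopped when no species that holds the substrate changes by six tenths of a point or more over the second half of the time
- run time (flask): 1.5 min

    catalyst intermediate B ⇌ free catalyst + target (K1 = 0.0087 M, k1 = 1.1 /s)
    free catalyst + impurity → spent catalyst A (k2 = 1.9 × 10⁵ /M/s)
    catalyst intermediate A → catalyst intermediate B (k3 = 0.21 /s)
    2 free catalyst → spent catalyst B (k4 = 910 /M/s)
    catalyst intermediate B + catalyst intermediate B ⇌ resting dimer (K5 = 1.4 × 10⁵ /M, k5 = 23000 /M/s)
    substrate + free catalyst ⇌ catalyst intermediate A (K6 = 13000 /M, k6 = 20000 /M/s)

Free catalyst binds substrate to catalyst intermediate A at 10.0 /s, but catalyst intermediate A falls back at 1.54 /s and passes on to catalyst intermediate B at 0.21 /s, so each capture goes forward with a chance of 12.0%. Catalyst intermediate B then releases target and free catalyst at 1.1 /s. Over the 8.33 captures that one passage costs, the molecule waits 4.76 s in catalyst intermediate A, 0.833 s as free catalyst and 0.909 s in catalyst intermediate B. Catalyst intermediate A is therefore the resting state of the working round. Together the waits make 6.50 s, the round time, the mean time a working catalyst molecule needs from one target to the next at the starting [substrate].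

The impurity removes one free catalyst per molecule, leaving 10.8 µM of the 15.0 µM charged. With free catalyst at its share of the round, the impurity lasts about 3.81 s, so against 90 s I count that loss from the start. My reckoning gives 29.9% target and, with what the two intermediates hold, a conversion of 31.8%. That leaves 68.2% of the substrate, so I call the flask still moving.

The forecast says it is still moving, with conversion 27% and target 25%, and holds that “free-catalyst dimerisation is too slow to shut it down”; its target stands below mine.

The simulation says it is still moving, with conversion 29.0% and target 27.2%, so the forecast's answers hold.

In this flask at 0.150 min, with substrate at 95.2%, catalyst intermediate A stands at 51.1% of the catalyst charged against 9.72% for catalyst intermediate B, a ratio of 5.26 beside the 5.24 of their waits in the round time. In this flask at 1.50 min, catalyst intermediate B releases target 18 times as fast as it enters resting dimer, forward rates alone. In the neighbour flask with 1.8 mol% free catalyst, 4.80 µM working over the same round time gives 13.3% target; computed, that neighbour flask holds 13.3%.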